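The ratio of nucleophile to electrophile in this flask, 1.80, is too small for a pseudo-first-order treatment, so we must follow [nucleophile] as it falls, and the first question is whether acid set free takes any of it away.

electrophile 10 mM; nucleophile 18.0 mM; free base 12.0 mM (fed, over 6.0 min); scavenger 15.0 mM; time 12 min

    electrophile + nucleophile → acid set free + product (k1 = 0.32 /M/s)
    nucleophile + acid set free ⇌ protonated nucleophile, settled at all times (K2 = 2800 /M)
    acid set free + free base ⇌ salt of the base, settled at all times (K3 = 2.6 × 10⁶ /M)
    crystals ⇌ acid set free, rate k4*(cs4 - [acid set free]) while solid is left; crystals form when [acid set free] > cs4 (cs4 = 4.3 mM, k4 = 0.37 /s)
    electrophile + acid set free ⇌ idle adduct, settled at all times (K5 = 110 /M)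
    acid set free + scavenger → scavenged by-product (k6 = 23 /M/s)

- amounts and yields of acid set free count crystals and idle adduct too
- given per volume of solution although it is solid: crystals
- run time (flask): 12 min

1. part of the electrophile that has reacted at 12 min
2. share of the unused nucleophile that is free and not bound as protonated nucleophile, at 12 min

We set up a small table of what each partner offers the acid set free, its equilibrium constant times its charge: free base 31200, nucleophile 50, electrophile 1.1. Reading down, the free base outbids the nucleophile by a factor of 619, and the electrophile bids less than the nucleophile. But the top row holds for the whole charge, and the feed brings 2.00 mM/min against 3.46 mM/min of acid made at the start, so we expect some nucleophile to be bound early on. The charge of free base exceeds the electrophile's, so we reckon that this loan is repaid and treat the nucleophile as free.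

Then [nucleophile] minus [electrophile] stays constant, and the rate law integrates. The excess clock, rate constant times excess of nucleophile over electrophile times time, is 1.84. The part of the electrophile left is the excess divided by (charged [nucleophile] times e to the clock, minus charged [electrophile]), which gives 7.71% left, so 92.3% reacted. Setting the scavenger aside, we count all acid as salt of the base, 9.23 mM, and step 3 then gives a free share of 99.6%.

The forecast gave 92% reacted (90% to 94%) and 99.7% free (99.5% to 99.9%), holding that “the run is close to plain second-order coupling”.

The flask gives 92.2% reacted and 99.7% free, and the joining of nucleophile with acid set free makes no difference to the part reacted. In the neighbour charged with 40 mM of electrophile the excess turns negative, −22.0 mM, and the clock reads −5.07. The same expression then gives 44.8% reacted, while that flask, whose charge of free base is smaller than its charge of electrophile, stands at 44.8%, with the nucleophile, now the limiting reagent, down to 0.529% of its charge.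

All constants are invented, and the outcome is calculated.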